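Atom labels (kept for all intermediates): ring O1, C2 (CH3), C3 (bears C10), C4 (bears the C7H2–C8 ester arm), C5 (bears the C11 methyl ester), C6.
Cuts, in retrosynthetic order: the aryl O–Si bonds and C10–H (back to the C10 aldehyde), O1–C2 (retro-oxa-Michael), C8–O (hydroxytyrosyl ester), C2–C3 (acetaldehyde unit), C4–C5 (Michael addition).
Feature used: in the ring O1–C2–C3–C4–C5=C6, O1 is the enol oxygen of the C5/C6 formyl-ester unit and C2 is β to C10 once C10 is an aldehyde, so O1–C2 is an oxa-Michael bond; that carbonyl makes C2 (reversible addition) and C3 (enolisation) exchangeable, while C4 is not.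
Forward: an amine-catalysed Michael addition joins C4–C5; thioester reduction closes an auxiliary pyran ring (the C10 lactol, bond O–C10); dehydration and acetal addition attach C2 to C3; the arm is oxidised to C8 and esterified; acid releases the (E)-ethylidene lactol; Et3N opens it and closes the target dihydropyran through O1–C2; reduction and desilylation finish.
Stereochemistry: C4 from the (R)-diphenylprolinol silyl ether catalyst; C2 and C3 by equilibration to the all-trans aldehyde relative to C4, then fixed by reduction of C10.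

Key step: step 15

Remark: the centres other than C4 that arise in steps 5–8 and 14 (C5, the anomeric C10, C3 and the methoxy-bearing C2) are all erased or re-set later, so those intermediates are carried as diastereomer mixtures. Locants inside systematic names belong to the compound named; C-labels in the text are the target labels.

Step 1
Reactants: 1 propane-1,3-diol
Product: 2 3-[(tert-butyldiphenylsilyl)oxy]propan-1-ol
Conditions: NaH (1.0 equiv), THF, 0 °C → rt; then TBDPSCl (1.0 equiv), rt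
Reagents that add atoms: tert-butyl(chloro)diphenylsilane, CC(C)(C)[Si](Cl)(c1ccccc1)c1ccccc1
Why: O-silylation of the sparingly soluble monosodium alkoxide of a symmetrical diol should stop at the mono-ether.

Step 2
Reactants: 2 3-[(tert-butyldiphenylsilyl)oxy]propan-1-ol
Product: 3 3-[(tert-butyldiphenylsilyl)oxy]propanal
Conditions: TEMPO (10 mol%), PhI(OAc)2 (1.1 equiv), CH2Cl2, rt
Reagents that add atoms: none
Why: the oxoammonium (TEMPO) oxidation of a primary alcohol stops at the aldehyde in dry CH2Cl2 and uses no base that could eliminate the β-silyloxy group.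

Step 3
Reactants: 3 3-[(tert-butyldiphenylsilyl)oxy]propanal; 4 (triphenylphosphoranylidene)acetaldehyde
Product: 5 (2E)-5-[(tert-butyldiphenylsilyl)oxy]pent-2-enal
Conditions: toluene, 80 °C
Reagents that add atoms: none
Why: Wittig olefination with the stabilised formylmethylene ylide gives the (E)-enal, and the ylide reacts faster with the saturated aldehyde than with the conjugated product.

Step 4
Reactants: 6 methyl 3-chloro-3-oxopropanoate
Product: 7 methyl 3-(ethylsulfanyl)-3-oxopropanoate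
Conditions: EtSH (1.1 equiv), pyridine (1.2 equiv), CH2Cl2, 0 °C → rt
Reagents that add atoms: ethanethiol, CCS
Why: acyl substitution of the acid chloride by the thiol (thioesterification) leaves the methyl ester untouched.

Step 5
Reactants: 5 (2E)-5-[(tert-butyldiphenylsilyl)oxy]pent-2-enal; 7 methyl 3-(ethylsulfanyl)-3-oxopropanoate
Product: 8 methyl (3S)-3-{2-[(tert-butyldiphenylsilyl)oxy]ethyl}-2-[(ethylsulfanyl)carbonyl]-5-oxopentanoate (epimers at the malonate carbon)
Conditions: (R)-2-[diphenyl(trimethylsilyloxy)methyl]pyrrolidine (15 mol%), PhCO2H (15 mol%), CH2Cl2, 0 °C → rt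
Reagents that add atoms: none
Why: iminium-ion-catalysed Michael addition of a malonate-type C–H acid to an enal (diarylprolinol silyl ether catalysis) forms C4–C5; the diphenyl(silyloxy)methyl group shields one face of the s-trans (E)-iminium ion, C5 adds to the other face of C4, and with the (R)-catalyst this should give (S) at C4.

Step 6
Reactants: 8 methyl (3S)-3-{2-[(tert-butyldiphenylsilyl)oxy]ethyl}-2-[(ethylsulfanyl)carbonyl]-5-oxopentanoate
Product: 10 methyl (4S)-4-{2-[(tert-butyldiphenylsilyl)oxy]ethyl}-2-hydroxy-3,4-dihydro-2H-pyran-5-carboxylate (anomeric mixture), via formyl ester 9 (not isolated)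
Conditions: Pd/C (10 wt%), Et3SiH (3 equiv), acetone, rt
Reagents that add atoms: none
Why: Fukuyama reduction converts only the thioester into an aldehyde (C6); the resulting formyl ester enolises and its enol oxygen adds to the C10 aldehyde, closing the six-membered lactol.

Step 7
Reactants: 10 methyl (4S)-4-{2-[(tert-butyldiphenylsilyl)oxy]ethyl}-2-hydroxy-3,4-dihydro-2H-pyran-5-carboxylate
Product: 12 methyl (4S)-4-{2-[(tert-butyldiphenylsilyl)oxy]ethyl}-4H-pyran-3-carboxylate, via anomeric mesylate 11 (not isolated)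
Conditions: MsCl (1.5 equiv), Et3N (4 equiv), CH2Cl2, −20 °C → rt
Reagents that add atoms: none
Why: sulfonylation of the lactol and elimination toward C3 is the usual dehydration of a 2-hydroxy-dihydropyran to the glycal-type enol ether C10=C3; C4–H is not acidic (its anion would be a cyclic eight-electron system), so C4 is kept.

Step 8
Reactants: 12 methyl (4S)-4-{2-[(tert-butyldiphenylsilyl)oxy]ethyl}-4H-pyran-3-carboxylate; 13 1,1-dimethoxyethane (acetaldehyde dimethyl acetal)
Product: 14 methyl (4S)-4-{2-[(tert-butyldiphenylsilyl)oxy]ethyl}-2-methoxy-3-(1-methoxyethyl)-3,4-dihydro-2H-pyran-5-carboxylate (diastereomer mixture)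
Conditions: BF3·OEt2 (0.2 equiv), 13 (5 equiv), CH2Cl2, −78 → −40 °C; Et3N quench
Reagents that add atoms: none
Why: Lewis-acid-mediated addition of an acetal to an enol ether (Mukaiyama-type) forms C2–C3: the methoxycarbenium ion attacks the electron-rich C3 of the O–C10=C3 enol ether (C5=C6 is deactivated by the ester) and methoxide capture at C10 leaves that carbon masked as a methyl acetal.

Step 9
Reactants: 14 methyl (4S)-4-{2-[(tert-butyldiphenylsilyl)oxy]ethyl}-2-methoxy-3-(1-methoxyethyl)-3,4-dihydro-2H-pyran-5-carboxylate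
Product: 15 methyl (4S)-4-(2-hydroxyethyl)-2-methoxy-3-(1-methoxyethyl)-3,4-dihydro-2H-pyran-5-carboxylate
Conditions: TBAF (1.2 equiv), AcOH (1.2 equiv), THF, 0 °C → rt
Reagents that add atoms: none
Why: fluoride cleavage of the silyl ether under acetic acid buffering leaves the acetal, the methyl ether and the ester untouched.

Step 10
Reactants: 15 methyl (4S)-4-(2-hydroxyethyl)-2-methoxy-3-(1-methoxyethyl)-3,4-dihydro-2H-pyran-5-carboxylate
Product: 16 2-[(4S)-2-methoxy-3-(1-methoxyethyl)-5-(methoxycarbonyl)-3,4-dihydro-2H-pyran-4-yl]acetic acid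
Conditions: TEMPO (20 mol%), PhI(OAc)2 (2.2 equiv), MeCN/H2O (1:1), rt
Reagents that add atoms: water, O
Why: TEMPO/PhI(OAc)2 in aqueous acetonitrile takes a primary alcohol through the aldehyde hydrate to the acid (C8), and the acetal and the ester-deactivated enol ether are inert to the oxoammonium oxidant.

Step 11
Reactants: 17 hydroxytyrosol, 2-(3,4-dihydroxyphenyl)ethan-1-ol
Product: 18 tert-butyl(2-{3,4-bis[(tert-butyldimethylsilyl)oxy]phenyl}ethoxy)dimethylsilane (tris-silyl ether)
Conditions: TBSCl (3.5 equiv), imidazole (7 equiv), DMF, rt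
Reagents that add atoms: tert-butyl(chloro)dimethylsilane, CC(C)(C)[Si](C)(C)Cl
Why: imidazole-promoted silylation is exhaustive for both phenols and the primary alcohol.

Step 12
Reactants: 18 tert-butyl(2-{3,4-bis[(tert-butyldimethylsilyl)oxy]phenyl}ethoxy)dimethylsilane
Product: 19 2-{3,4-bis[(tert-butyldimethylsilyl)oxy]phenyl}ethan-1-ol
Conditions: camphorsulfonic acid (10 mol%), MeOH/CH2Cl2 (1:1), 0 °C
Reagents that add atoms: none
Why: acid-catalysed methanolysis removes the alkyl silyl ether much faster than the aryl silyl ethers, which are acid-stable.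

Step 13
Reactants: 16 2-[(4S)-2-methoxy-3-(1-methoxyethyl)-5-(methoxycarbonyl)-3,4-dihydro-2H-pyran-4-yl]acetic acid; 19 2-{3,4-bis[(tert-butyldimethylsilyl)oxy]phenyl}ethan-1-ol
Product: 20 methyl (4S)-4-[2-(2-{3,4-bis[(tert-butyldimethylsilyl)oxy]phenyl}ethoxy)-2-oxoethyl]-2-methoxy-3-(1-methoxyethyl)-3,4-dihydro-2H-pyran-5-carboxylate
Conditions: DCC (1.2 equiv), DMAP (10 mol%), CH2Cl2, 0 °C → rt
Reagents that add atoms: none
Why: Steglich esterification of the acid with the primary alcohol forms the C8–O bond, and no stereocentre lies α to the activated carboxyl.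

Step 14
Reactants: 20 methyl (4S)-4-[2-(2-{3,4-bis[(tert-butyldimethylsilyl)oxy]phenyl}ethoxy)-2-oxoethyl]-2-methoxy-3-(1-methoxyethyl)-3,4-dihydro-2H-pyran-5-carboxylate
Product: 22 methyl (3E,4S)-4-[2-(2-{3,4-bis[(tert-butyldimethylsilyl)oxy]phenyl}ethoxy)-2-oxoethyl]-3-ethylidene-2-hydroxy-3,4-dihydro-2H-pyran-5-carboxylate (anomeric mixture), via methoxy lactol 21 (not isolated)
Conditions: TsOH·H2O (20 mol%), acetone/H2O (10:1), 45 °C
Reagents that add atoms: water, O
Why: acid hydrolysis of the methyl acetal frees the C10 lactol/aldehyde, whose enol expels the β-methoxy group at C2 (the usual hydrolysis–elimination of a β-alkoxy acetal to an enal) to give the conjugated, thermodynamically preferred (E)-ethylidene aldehyde held as its lactol; aryl silyl ethers and both esters should tolerate the mild acid, and material that still carries the C2 methoxy group can be taken into step 15, where base completes the elimination.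

Step 15
Reactants: 22 methyl (3E,4S)-4-[2-(2-{3,4-bis[(tert-butyldimethylsilyl)oxy]phenyl}ethoxy)-2-oxoethyl]-3-ethylidene-2-hydroxy-3,4-dihydro-2H-pyran-5-carboxylate
Product: 24 methyl (2R,3S,4S)-4-[2-(2-{3,4-bis[(tert-butyldimethylsilyl)oxy]phenyl}ethoxy)-2-oxoethyl]-3-formyl-2-methyl-3,4-dihydro-2H-pyran-5-carboxylate, via open-chain enol enal 23 (not isolated)
Conditions: Et3N (2 equiv), CH2Cl2, rt, argon
Reagents that add atoms: none
Why: Et3N shifts the ring–chain equilibrium of the lactol to the open (E)-ethylidene enal 23 and deprotonates the acidic enol of the formyl ester, whose oxygen (the future O1) adds in conjugate fashion to C2; the C10 enolate so formed is protonated at C3. The closest known reaction type is the base-mediated intramolecular oxa-Michael addition of a 1,3-dicarbonyl enol to an enal, the closure that ethylidene secoiridoid dialdehydes undergo. The ring O1–C2–C3–C4–C5=C6 closes in the 6-endo-trig mode, both alkene carbons C2 and C3 ending inside the ring. C2 is controlled by the reversibility of the O1–C2 bond (retro-oxa-Michael through the C10 enolate) and C3 by enolisation of the aldehyde, so both should settle, relative to the fixed C4 centre, in the arrangement with methyl, formyl and acetate arm mutually trans. The step needs thermodynamic diastereoselection and attack at C2 of the enal only; the substrate secures this because C4–H is neither α to a carbonyl nor β to a leaving group, the 1,2-adduct (the lactol) is only a reversible reservoir, O1 and C2 stand in a 1,5-relationship, and Et3N is too weak to affect the esters or the aryl silyl ethers. A minor C2 epimer, if present at equilibrium, would be removed by chromatography after step 16.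

Step 16
Reactants: 24 methyl (2R,3S,4S)-4-[2-(2-{3,4-bis[(tert-butyldimethylsilyl)oxy]phenyl}ethoxy)-2-oxoethyl]-3-formyl-2-methyl-3,4-dihydro-2H-pyran-5-carboxylate
Product: 25 methyl (2R,3R,4S)-4-[2-(2-{3,4-bis[(tert-butyldimethylsilyl)oxy]phenyl}ethoxy)-2-oxoethyl]-3-(hydroxymethyl)-2-methyl-3,4-dihydro-2H-pyran-5-carboxylate
Conditions: NaBH4 (1 equiv), THF/MeOH (4:1), −40 °C; pH 7 phosphate buffer
Reagents that add atoms: none
Why: at low temperature NaBH4 reduces the aldehyde much faster than the esters or the ester-conjugated enol ether; removing the C10 carbonyl closes both the retro-oxa-Michael and the enolisation pathways, so C2 and C3 are fixed, and the cold neutral quench avoids lactonisation of the new hydroxyl onto C8.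

Step 17
Reactants: 25 methyl (2R,3R,4S)-4-[2-(2-{3,4-bis[(tert-butyldimethylsilyl)oxy]phenyl}ethoxy)-2-oxoethyl]-3-(hydroxymethyl)-2-methyl-3,4-dihydro-2H-pyran-5-carboxylate
Product: 26 methyl (2R,3R,4S)-4-{2-[2-(3,4-dihydroxyphenyl)ethoxy]-2-oxoethyl}-3-(hydroxymethyl)-2-methyl-3,4-dihydro-2H-pyran-5-carboxylate (CNP0204147.1)
Conditions: HF·pyridine, pyridine/THF, 0 °C → rt
Reagents that add atoms: none
Why: fluoride cleavage of the two aryl silyl ethers under buffered, non-basic conditions avoids the phenoxide/alkoxide conditions that would favour lactonisation or air oxidation of the catechol.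

Compound list
1 | propane-1,3-diol | OCCCO | starting material
2 | 3-[(tert-butyldiphenylsilyl)oxy]propan-1-ol | OCCCO[Si](c1ccccc1)(c1ccccc1)C(C)(C)C | intermediate
3 | 3-[(tert-butyldiphenylsilyl)oxy]propanal | O=CCCO[Si](c1ccccc1)(c1ccccc1)C(C)(C)C | intermediate
4 | (triphenylphosphoranylidene)acetaldehyde | O=CC=P(c1ccccc1)(c1ccccc1)c1ccccc1 | starting material
5 | (2E)-5-[(tert-butyldiphenylsilyl)oxy]pent-2-enal | O=C/C=C/CCO[Si](c1ccccc1)(c1ccccc1)C(C)(C)C | intermediate
6 | methyl 3-chloro-3-oxopropanoate | COC(=O)CC(=O)Cl | starting material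
7 | methyl 3-(ethylsulfanyl)-3-oxopropanoate | COC(=O)CC(=O)SCC | intermediate
8 | methyl (3S)-3-{2-[(tert-butyldiphenylsilyl)oxy]ethyl}-2-[(ethylsulfanyl)carbonyl]-5-oxopentanoate | COC(=O)C(C(=O)SCC)[C@H](CC=O)CCO[Si](c1ccccc1)(c1ccccc1)C(C)(C)C | intermediate
9 | methyl (3S)-3-{2-[(tert-butyldiphenylsilyl)oxy]ethyl}-2-formyl-5-oxopentanoate (formyl ester, drawn as the dialdehyde; not isolated) | COC(=O)C(C=O)[C@H](CC=O)CCO[Si](c1ccccc1)(c1ccccc1)C(C)(C)C | intermediate
10 | methyl (4S)-4-{2-[(tert-butyldiphenylsilyl)oxy]ethyl}-2-hydroxy-3,4-dihydro-2H-pyran-5-carboxylate | COC(=O)C1=COC(O)C[C@@H]1CCO[Si](c1ccccc1)(c1ccccc1)C(C)(C)C | intermediate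
11 | methyl (4S)-4-{2-[(tert-butyldiphenylsilyl)oxy]ethyl}-2-[(methanesulfonyl)oxy]-3,4-dihydro-2H-pyran-5-carboxylate (anomeric mesylate; not isolated) | COC(=O)C1=COC(OS(C)(=O)=O)C[C@@H]1CCO[Si](c1ccccc1)(c1ccccc1)C(C)(C)C | intermediate
12 | methyl (4S)-4-{2-[(tert-butyldiphenylsilyl)oxy]ethyl}-4H-pyran-3-carboxylate | COC(=O)C1=COC=C[C@@H]1CCO[Si](c1ccccc1)(c1ccccc1)C(C)(C)C | intermediate
13 | 1,1-dimethoxyethane | CC(OC)OC | starting material
14 | methyl (4S)-4-{2-[(tert-butyldiphenylsilyl)oxy]ethyl}-2-methoxy-3-(1-methoxyethyl)-3,4-dihydro-2H-pyran-5-carboxylate | COC(=O)C1=COC(OC)C(C(C)OC)[C@@H]1CCO[Si](c1ccccc1)(c1ccccc1)C(C)(C)C | intermediate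
15 | methyl (4S)-4-(2-hydroxyethyl)-2-methoxy-3-(1-methoxyethyl)-3,4-dihydro-2H-pyran-5-carboxylate | COC(=O)C1=COC(OC)C(C(C)OC)[C@@H]1CCO | intermediate
16 | 2-[(4S)-2-methoxy-3-(1-methoxyethyl)-5-(methoxycarbonyl)-3,4-dihydro-2H-pyran-4-yl]acetic acid | COC(=O)C1=COC(OC)C(C(C)OC)[C@@H]1CC(=O)O | intermediate
17 | hydroxytyrosol, 2-(3,4-dihydroxyphenyl)ethan-1-ol | OCCc1ccc(O)c(O)c1 | starting material
18 | tert-butyl(2-{3,4-bis[(tert-butyldimethylsilyl)oxy]phenyl}ethoxy)dimethylsilane | CC(C)(C)[Si](C)(C)OCCc1ccc(O[Si](C)(C)C(C)(C)C)c(O[Si](C)(C)C(C)(C)C)c1 | intermediate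
19 | 2-{3,4-bis[(tert-butyldimethylsilyl)oxy]phenyl}ethan-1-ol | OCCc1ccc(O[Si](C)(C)C(C)(C)C)c(O[Si](C)(C)C(C)(C)C)c1 | intermediate
20 | methyl (4S)-4-[2-(2-{3,4-bis[(tert-butyldimethylsilyl)oxy]phenyl}ethoxy)-2-oxoethyl]-2-methoxy-3-(1-methoxyethyl)-3,4-dihydro-2H-pyran-5-carboxylate | COC(=O)C1=COC(OC)C(C(C)OC)[C@@H]1CC(=O)OCCc1ccc(O[Si](C)(C)C(C)(C)C)c(O[Si](C)(C)C(C)(C)C)c1 | intermediate
21 | methyl (4S)-4-[2-(2-{3,4-bis[(tert-butyldimethylsilyl)oxy]phenyl}ethoxy)-2-oxoethyl]-2-hydroxy-3-(1-methoxyethyl)-3,4-dihydro-2H-pyran-5-carboxylate (methoxy lactol; not isolated) | COC(=O)C1=COC(O)C(C(C)OC)[C@@H]1CC(=O)OCCc1ccc(O[Si](C)(C)C(C)(C)C)c(O[Si](C)(C)C(C)(C)C)c1 | intermediate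
22 | methyl (3E,4S)-4-[2-(2-{3,4-bis[(tert-butyldimethylsilyl)oxy]phenyl}ethoxy)-2-oxoethyl]-3-ethylidene-2-hydroxy-3,4-dihydro-2H-pyran-5-carboxylate | COC(=O)C1=COC(O)/C(=C/C)[C@@H]1CC(=O)OCCc1ccc(O[Si](C)(C)C(C)(C)C)c(O[Si](C)(C)C(C)(C)C)c1 | intermediate
23 | 5-(2-{3,4-bis[(tert-butyldimethylsilyl)oxy]phenyl}ethyl) 1-methyl (3S)-2-(hydroxymethylidene)-3-[(2E)-1-oxobut-2-en-2-yl]pentanedioate (open-chain enol enal; not isolated) | COC(=O)C(=CO)[C@@H](CC(=O)OCCc1ccc(O[Si](C)(C)C(C)(C)C)c(O[Si](C)(C)C(C)(C)C)c1)\C(=C/C)C=O | intermediate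
24 | methyl (2R,3S,4S)-4-[2-(2-{3,4-bis[(tert-butyldimethylsilyl)oxy]phenyl}ethoxy)-2-oxoethyl]-3-formyl-2-methyl-3,4-dihydro-2H-pyran-5-carboxylate | COC(=O)C1=CO[C@H](C)[C@@H](C=O)[C@@H]1CC(=O)OCCc1ccc(O[Si](C)(C)C(C)(C)C)c(O[Si](C)(C)C(C)(C)C)c1 | intermediate
25 | methyl (2R,3R,4S)-4-[2-(2-{3,4-bis[(tert-butyldimethylsilyl)oxy]phenyl}ethoxy)-2-oxoethyl]-3-(hydroxymethyl)-2-methyl-3,4-dihydro-2H-pyran-5-carboxylate | COC(=O)C1=CO[C@H](C)[C@@H](CO)[C@@H]1CC(=O)OCCc1ccc(O[Si](C)(C)C(C)(C)C)c(O[Si](C)(C)C(C)(C)C)c1 | intermediate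
26 | methyl (2R,3R,4S)-4-{2-[2-(3,4-dihydroxyphenyl)ethoxy]-2-oxoethyl}-3-(hydroxymethyl)-2-methyl-3,4-dihydro-2H-pyran-5-carboxylate | COC(=O)C1=CO[C@H](C)[C@@H](CO)[C@@H]1CC(=O)OCCc1ccc(O)c(O)c1 | target

Total step count: 17.
Longest linear sequence: 14 steps (steps 1–3, 5–10, 13–17).

Steps most likely to fail

Step 8. The electron-rich enol ether may oligomerise under the cationic conditions, or methanol may add across C10=C3 under proton catalysis in place of C–C bond formation. The fallback sets out from 12 and builds the C2 unit by formylation and Grignard addition. Vilsmeier–Haack formylation (POCl3, DMF; aqueous NaOAc) at C3 should give methyl (4S)-4-{2-[(tert-butyldiphenylsilyl)oxy]ethyl}-5-formyl-4H-pyran-3-carboxylate F1. MeMgBr (THF, −78 °C) adds to the formyl group to give methyl (4S)-4-{2-[(tert-butyldiphenylsilyl)oxy]ethyl}-5-(1-hydroxyethyl)-4H-pyran-3-carboxylate F2. Pyridinium p-toluenesulfonate in MeOH ionises the vinylogous carbinol and methanol is captured at C10 (Ferrier-type allylic transposition), giving methyl (3E,4S)-4-{2-[(tert-butyldiphenylsilyl)oxy]ethyl}-3-ethylidene-2-methoxy-3,4-dihydro-2H-pyran-5-carboxylate F3. The conditions of steps 9, 10 and 13 then give in turn methyl (3E,4S)-3-ethylidene-4-(2-hydroxyethyl)-2-methoxy-3,4-dihydro-2H-pyran-5-carboxylate F4, 2-[(3E,4S)-3-ethylidene-2-methoxy-5-(methoxycarbonyl)-3,4-dihydro-2H-pyran-4-yl]acetic acid F5 and, with 19, methyl (3E,4S)-4-[2-(2-{3,4-bis[(tert-butyldimethylsilyl)oxy]phenyl}ethoxy)-2-oxoethyl]-3-ethylidene-2-methoxy-3,4-dihydro-2H-pyran-5-carboxylate F6. Dilute aqueous acid hydrolyses this allylic acetal, and the fallback rejoins the route at 22.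

Step 14. Loss of methanol from C2 may lag behind acetal hydrolysis, and longer exposure to acid may begin to cleave the aryl silyl ethers. The fallback sets out from 20 and separates the two events. Me3SiOTf/i-Pr2NEt (CH2Cl2, −20 °C) converts the acetal into the enol ether methyl (4S)-4-[2-(2-{3,4-bis[(tert-butyldimethylsilyl)oxy]phenyl}ethoxy)-2-oxoethyl]-5-(1-methoxyethyl)-4H-pyran-3-carboxylate F7. Its methoxy group is now allylic and vinylogous to the ring oxygen, so brief contact with dilute aqueous acid at 0 °C should ionise it; water capture at C10 returns the route to 22.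

Step 15. Thermodynamic funnelling may be incomplete, with the C2 epimer persisting at equilibrium, or equilibration may be slow. The fallback sets out from 22 and replaces single-pass equilibration by a separate-and-recycle loop. The equilibrated aldehyde mixture is reduced directly under the conditions of step 16, and 25 is separated by chromatography from methyl (2S,3R,4S)-4-[2-(2-{3,4-bis[(tert-butyldimethylsilyl)oxy]phenyl}ethoxy)-2-oxoethyl]-3-(hydroxymethyl)-2-methyl-3,4-dihydro-2H-pyran-5-carboxylate F8. This is re-oxidised with Dess–Martin periodinane to methyl (2S,3S,4S)-4-[2-(2-{3,4-bis[(tert-butyldimethylsilyl)oxy]phenyl}ethoxy)-2-oxoethyl]-3-formyl-2-methyl-3,4-dihydro-2H-pyran-5-carboxylate F9, which on renewed exposure to Et3N re-enters the retro-oxa-Michael equilibrium and rejoins the route at 24.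

Further compounds
F1 | step 8 | methyl (4S)-4-{2-[(tert-butyldiphenylsilyl)oxy]ethyl}-5-formyl-4H-pyran-3-carboxylate | COC(=O)C1=COC=C(C=O)[C@@H]1CCO[Si](c1ccccc1)(c1ccccc1)C(C)(C)C
F2 | step 8 | methyl (4S)-4-{2-[(tert-butyldiphenylsilyl)oxy]ethyl}-5-(1-hydroxyethyl)-4H-pyran-3-carboxylate | COC(=O)C1=COC=C(C(C)O)[C@@H]1CCO[Si](c1ccccc1)(c1ccccc1)C(C)(C)C
F3 | step 8 | methyl (3E,4S)-4-{2-[(tert-butyldiphenylsilyl)oxy]ethyl}-3-ethylidene-2-methoxy-3,4-dihydro-2H-pyran-5-carboxylate | COC(=O)C1=COC(OC)/C(=C/C)[C@@H]1CCO[Si](c1ccccc1)(c1ccccc1)C(C)(C)C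
F4 | step 8 | methyl (3E,4S)-3-ethylidene-4-(2-hydroxyethyl)-2-methoxy-3,4-dihydro-2H-pyran-5-carboxylate | COC(=O)C1=COC(OC)/C(=C/C)[C@@H]1CCO
F5 | step 8 | 2-[(3E,4S)-3-ethylidene-2-methoxy-5-(methoxycarbonyl)-3,4-dihydro-2H-pyran-4-yl]acetic acid | COC(=O)C1=COC(OC)/C(=C/C)[C@@H]1CC(=O)O
F6 | step 8 | methyl (3E,4S)-4-[2-(2-{3,4-bis[(tert-butyldimethylsilyl)oxy]phenyl}ethoxy)-2-oxoethyl]-3-ethylidene-2-methoxy-3,4-dihydro-2H-pyran-5-carboxylate | COC(=O)C1=COC(OC)/C(=C/C)[C@@H]1CC(=O)OCCc1ccc(O[Si](C)(C)C(C)(C)C)c(O[Si](C)(C)C(C)(C)C)c1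
F7 | step 14 | methyl (4S)-4-[2-(2-{3,4-bis[(tert-butyldimethylsilyl)oxy]phenyl}ethoxy)-2-oxoethyl]-5-(1-methoxyethyl)-4H-pyran-3-carboxylate | COC(=O)C1=COC=C(C(C)OC)[C@@H]1CC(=O)OCCc1ccc(O[Si](C)(C)C(C)(C)C)c(O[Si](C)(C)C(C)(C)C)c1
F8 | step 15 | methyl (2S,3R,4S)-4-[2-(2-{3,4-bis[(tert-butyldimethylsilyl)oxy]phenyl}ethoxy)-2-oxoethyl]-3-(hydroxymethyl)-2-methyl-3,4-dihydro-2H-pyran-5-carboxylate | COC(=O)C1=CO[C@@H](C)[C@@H](CO)[C@@H]1CC(=O)OCCc1ccc(O[Si](C)(C)C(C)(C)C)c(O[Si](C)(C)C(C)(C)C)c1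
F9 | step 15 | methyl (2S,3S,4S)-4-[2-(2-{3,4-bis[(tert-butyldimethylsilyl)oxy]phenyl}ethoxy)-2-oxoethyl]-3-formyl-2-methyl-3,4-dihydro-2H-pyran-5-carboxylate | COC(=O)C1=CO[C@@H](C)[C@@H](C=O)[C@@H]1CC(=O)OCCc1ccc(O[Si](C)(C)C(C)(C)C)c(O[Si](C)(C)C(C)(C)C)c1
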